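**Strategy**

Everything rests on cutting the bond between the β-carbon of the E-propenoate (the CH next to the central ring) and C1 of the central 3-hydroxy-4-aryloxyphenyl ring, para to the ether oxygen that carries the coumarin. A Mizoroki–Heck arylation makes this bond: the aryl iodide is the complete 3-aryloxy-6,7-dihydroxycoumarin (from a Perkin coumarin synthesis), the alkene is the O2-acrylate of PMB-protected natural (R)-danshensu. The step exploits the unsubstituted terminal CH2 of the acrylate and the lone C–I bond; in one operation it joins both halves and sets the E double bond, leaving the purchased (R) centre untouched. Acidolysis of three PMB groups finishes the synthesis.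

Key step: step 6

Assumption: sodium (R)-3-(3,4-dihydroxyphenyl)lactate (sodium danshensu, the natural enantiomer) is taken as a commercial starting material. Its C2 already has the (R) configuration of the target, and no step breaks a bond at this carbon.

**Route**

Step 1
Reactants: 1 4-iodo-2-methoxyphenol
Product: 2 2-(4-iodo-2-methoxyphenoxy)acetic acid
Conditions: ClCH2CO2H, NaOH, H2O, reflux; then HCl
Reagents that add atoms: chloroacetic acid, OC(=O)CCl
Why: Williamson ether synthesis, in which the phenoxide displaces chloride from chloroacetate by SN2; the aryl iodide and the methyl ether are inert to aqueous base, and the acid should precipitate on acidification.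

Step 2
Reactants: 2 2-(4-iodo-2-methoxyphenoxy)acetic acid; 3 2-hydroxy-4,5-dimethoxybenzaldehyde
Product: 5 3-(4-iodo-2-methoxyphenoxy)-6,7-dimethoxy-2H-chromen-2-one, via aryl ester 4 (not isolated)
Conditions: Ac2O, Et3N, 120 °C
Reagents that add atoms: none
Why: Perkin–Oglialoro coumarin synthesis, in which the mixed anhydride of 2 acylates the phenol of 3 to ester 4, whose α-aryloxy CH2 undergoes amine-mediated intramolecular aldol condensation onto the ortho formyl group and dehydration to the 3-aryloxycoumarin; no free hydroxyl remains to be acetylated.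

Step 3
Reactants: 5 3-(4-iodo-2-methoxyphenoxy)-6,7-dimethoxy-2H-chromen-2-one
Product: 6 6,7-dihydroxy-3-(2-hydroxy-4-iodophenoxy)-2H-chromen-2-one
Conditions: BBr3 (excess), CH2Cl2, −78 °C to rt; then H2O
Reagents that add atoms: none
Why: BBr3 demethylation of aryl methyl ethers (boron–oxygen adduct, then bromide attack on methyl), a standard operation on methoxycoumarins that leaves the lactone, the aryl–O–vinyl ether and the aryl iodide intact.

Step 4
Reactants: 7 sodium (R)-3-(3,4-dihydroxyphenyl)-2-hydroxypropanoate
Product: 8 4-methoxybenzyl (R)-3-[3,4-bis(4-methoxybenzyloxy)phenyl]-2-hydroxypropanoate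
Conditions: PMBCl (3.2 equiv), K2CO3, Bu4NI (cat.), DMF, 40 °C, Ar
Reagents that add atoms: 4-methoxybenzyl chloride, COc1ccc(CCl)cc1
Why: Chemoselective O-alkylation (Williamson and carboxylate alkylation), since carbonate ionises only the two phenols and the carboxylate, so the secondary alcohol at C2 should stay free; the weak base does not touch the (R) centre.

Step 5
Reactants: 8 4-methoxybenzyl (R)-3-[3,4-bis(4-methoxybenzyloxy)phenyl]-2-hydroxypropanoate
Product: 9 4-methoxybenzyl (R)-2-(acryloyloxy)-3-[3,4-bis(4-methoxybenzyloxy)phenyl]propanoate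
Conditions: acryloyl chloride, Et3N, BHT (trace), CH2Cl2, −20 to 0 °C
Reagents that add atoms: acryloyl chloride, C=CC(=O)Cl
Why: Esterification of the secondary alcohol with an acid chloride, which proceeds with retention because the C2–O bond is not broken, so the (R) configuration is carried over.

Step 6
Reactants: 6 6,7-dihydroxy-3-(2-hydroxy-4-iodophenoxy)-2H-chromen-2-one; 9 4-methoxybenzyl (R)-2-(acryloyloxy)-3-[3,4-bis(4-methoxybenzyloxy)phenyl]propanoate
Product: 10 4-methoxybenzyl (R)-3-[3,4-bis(4-methoxybenzyloxy)phenyl]-2-{[(E)-3-{4-[(6,7-dihydroxy-2-oxo-2H-chromen-3-yl)oxy]-3-hydroxyphenyl}prop-2-enoyl]oxy}propanoate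
Conditions: Pd(OAc)2 (5 mol %), Bu4NCl, NaHCO3, DMF, 60 °C, Ar
Reagents that add atoms: none
Why: Mizoroki–Heck reaction under ligand-free Jeffery conditions: Pd(0) inserts into the only C–I bond of 6, the arylpalladium adds syn across the acrylate C=C of 9 with the aryl group going to the unsubstituted terminal carbon (the regiochemistry typical of electron-poor monosubstituted alkenes), and syn β-hydride elimination from the rotamer with aryl and ester anti releases the E-cinnamate while bicarbonate regenerates Pd(0). The closest known reaction type is the Heck coupling of unprotected iodophenols with acrylate esters. No ring is closed and no stereocentre is formed; the (R) centre of 9 lies two atoms from the reacting alkene and should not be epimerised by bicarbonate at 60 °C. The step needs chemoselectivity for the terminal acrylate over the trisubstituted, oxygen-bearing C3=C4 bond of the coumarin, which the much faster insertion of a monosubstituted electron-poor alkene should secure, and tolerance of three free phenols, which the weak base and the absence of phosphine (no phosphine-catalysed oxa-Michael addition) are meant to secure.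

Step 7
Reactants: 10 the Heck product (PMB ester, bis-PMB ether)
Product: 11 (R)-3-(3,4-dihydroxyphenyl)-2-{[(E)-3-{4-[(6,7-dihydroxy-2-oxo-2H-chromen-3-yl)oxy]-3-hydroxyphenyl}prop-2-enoyl]oxy}propanoic acid (target)
Conditions: TFA, pentamethylbenzene (10 equiv), CH2Cl2, 0 °C to rt, dark
Reagents that add atoms: none
Why: Acidolysis (SN1) of the two p-methoxybenzyl aryl ethers and the p-methoxybenzyl ester, with the PMB cations trapped by pentamethylbenzene in a Friedel–Crafts reaction so that they do not alkylate the catechol rings; the cinnamate ester, the lactone, the E-alkene and the (R) centre are stable to non-nucleophilic acid.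

**Compound list**

1 | 4-iodo-2-methoxyphenol | COc1cc(I)ccc1O | starting material
2 | 2-(4-iodo-2-methoxyphenoxy)acetic acid | COc1cc(I)ccc1OCC(=O)O | intermediate
3 | 2-hydroxy-4,5-dimethoxybenzaldehyde | COc1cc(O)c(C=O)cc1OC | starting material
4 | 2-formyl-4,5-dimethoxyphenyl 2-(4-iodo-2-methoxyphenoxy)acetate | COc1cc(OC(=O)COc2ccc(I)cc2OC)c(C=O)cc1OC | intermediate
5 | 3-(4-iodo-2-methoxyphenoxy)-6,7-dimethoxy-2H-chromen-2-one | O=c1oc2cc(OC)c(OC)cc2cc1Oc1ccc(I)cc1OC | intermediate
6 | 6,7-dihydroxy-3-(2-hydroxy-4-iodophenoxy)-2H-chromen-2-one | O=c1oc2cc(O)c(O)cc2cc1Oc1ccc(I)cc1O | intermediate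
7 | sodium (R)-3-(3,4-dihydroxyphenyl)-2-hydroxypropanoate (sodium danshensu) | [Na+].[O-]C(=O)[C@H](O)Cc1ccc(O)c(O)c1 | starting material
8 | 4-methoxybenzyl (R)-3-[3,4-bis(4-methoxybenzyloxy)phenyl]-2-hydroxypropanoate | COc1ccc(COC(=O)[C@H](O)Cc2ccc(OCc3ccc(OC)cc3)c(OCc3ccc(OC)cc3)c2)cc1 | intermediate
9 | 4-methoxybenzyl (R)-2-(acryloyloxy)-3-[3,4-bis(4-methoxybenzyloxy)phenyl]propanoate | C=CC(=O)O[C@H](Cc1ccc(OCc2ccc(OC)cc2)c(OCc2ccc(OC)cc2)c1)C(=O)OCc1ccc(OC)cc1 | intermediate
10 | 4-methoxybenzyl (R)-3-[3,4-bis(4-methoxybenzyloxy)phenyl]-2-{[(E)-3-{4-[(6,7-dihydroxy-2-oxo-2H-chromen-3-yl)oxy]-3-hydroxyphenyl}prop-2-enoyl]oxy}propanoate | O=C(/C=C/c1ccc(Oc2cc3cc(O)c(O)cc3oc2=O)c(O)c1)O[C@H](Cc1ccc(OCc2ccc(OC)cc2)c(OCc2ccc(OC)cc2)c1)C(=O)OCc1ccc(OC)cc1 | intermediate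
11 | (R)-3-(3,4-dihydroxyphenyl)-2-{[(E)-3-{4-[(6,7-dihydroxy-2-oxo-2H-chromen-3-yl)oxy]-3-hydroxyphenyl}prop-2-enoyl]oxy}propanoic acid | O=C(/C=C/c1ccc(Oc2cc3cc(O)c(O)cc3oc2=O)c(O)c1)O[C@H](Cc1ccc(O)c(O)c1)C(=O)O | target

**Summary**

Total step count: 7
Longest linear sequence: 5 steps (steps 1, 2, 3, 6, 7)

**Steps most likely to fail, with fallbacks**

Step 6. The free catechol and phenol of the iodide may bind or reduce the palladium catalyst to inactive metal, or a phenoxide may add to the acrylate in an oxa-Michael reaction, so that the coupling stalls. The fallback masks the phenols before the coupling. It sets out from 6, which is alkylated with PMBCl and K2CO3 in DMF to 3-[4-iodo-2-(4-methoxybenzyloxy)phenoxy]-6,7-bis(4-methoxybenzyloxy)-2H-chromen-2-one F1. This iodide is coupled with 9 under the conditions of step 6 to the fully PMB-protected cinnamate F2. Acidolysis under the conditions of step 7 (TFA, pentamethylbenzene) then removes all six PMB groups and comes back to the route at 11.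

Step 2. In hot acetic anhydride the phenol of 3 may be acetylated instead of acylated by 2, so that acetate is built into a 3-unsubstituted coumarin, and the aldol closure onto the electron-rich aldehyde may be slow. The fallback separates acylation from ring closure. It sets out from 2, which is converted with oxalyl chloride and catalytic DMF in CH2Cl2 to 2-(4-iodo-2-methoxyphenoxy)acetyl chloride F3. This acylates 3 (Et3N, CH2Cl2, 0 °C) to give ester 4, now isolated. Ester 4 is cyclised by intramolecular aldol condensation with K2CO3 in refluxing acetone, and the fallback comes back to the route at 5.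

Step 7. The p-methoxybenzyl cations may alkylate the electron-rich catechol rings faster than the scavenger traps them, or the three groups may be lost at unequal rates, so that mixtures result. The fallback replaces the benzylic protecting groups by acetals that are cleaved by hydrolysis. It sets out from 7, which with MOMCl and K2CO3 in DMF at 0 °C should give methoxymethyl (R)-3-[3,4-bis(methoxymethoxy)phenyl]-2-hydroxypropanoate F4. Acryloyl chloride and Et3N convert it to methoxymethyl (R)-2-(acryloyloxy)-3-[3,4-bis(methoxymethoxy)phenyl]propanoate F5. Heck coupling of F5 with 6 under the conditions of step 6 gives the MOM-protected cinnamate F6. Hydrolysis with 2 M HCl in THF at 40 °C removes the MOM ester and both MOM ethers and comes back to the route at 11.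

**Further compounds**

F1 | step 6 | 3-[4-iodo-2-(4-methoxybenzyloxy)phenoxy]-6,7-bis(4-methoxybenzyloxy)-2H-chromen-2-one | O=c1oc2cc(OCc3ccc(OC)cc3)c(OCc3ccc(OC)cc3)cc2cc1Oc1ccc(I)cc1OCc1ccc(OC)cc1
F2 | step 6 | 4-methoxybenzyl (R)-3-[3,4-bis(4-methoxybenzyloxy)phenyl]-2-{[(E)-3-{4-[(6,7-bis(4-methoxybenzyloxy)-2-oxo-2H-chromen-3-yl)oxy]-3-(4-methoxybenzyloxy)phenyl}prop-2-enoyl]oxy}propanoate | O=C(/C=C/c1ccc(Oc2cc3cc(OCc4ccc(OC)cc4)c(OCc4ccc(OC)cc4)cc3oc2=O)c(OCc2ccc(OC)cc2)c1)O[C@H](Cc1ccc(OCc2ccc(OC)cc2)c(OCc2ccc(OC)cc2)c1)C(=O)OCc1ccc(OC)cc1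
F3 | step 2 | 2-(4-iodo-2-methoxyphenoxy)acetyl chloride | COc1cc(I)ccc1OCC(=O)Cl
F4 | step 7 | methoxymethyl (R)-3-[3,4-bis(methoxymethoxy)phenyl]-2-hydroxypropanoate | COCOC(=O)[C@H](O)Cc1ccc(OCOC)c(OCOC)c1
F5 | step 7 | methoxymethyl (R)-2-(acryloyloxy)-3-[3,4-bis(methoxymethoxy)phenyl]propanoate | C=CC(=O)O[C@H](Cc1ccc(OCOC)c(OCOC)c1)C(=O)OCOC
F6 | step 7 | methoxymethyl (R)-3-[3,4-bis(methoxymethoxy)phenyl]-2-{[(E)-3-{4-[(6,7-dihydroxy-2-oxo-2H-chromen-3-yl)oxy]-3-hydroxyphenyl}prop-2-enoyl]oxy}propanoate | O=C(/C=C/c1ccc(Oc2cc3cc(O)c(O)cc3oc2=O)c(O)c1)O[C@H](Cc1ccc(OCOC)c(OCOC)c1)C(=O)OCOC
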